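**Retrosynthetic overview**

1. The target is read as a trans-fused octahydronaphthalene (locants as in compound 20: C-2 carries the acrylic acid, C-4a the methyl, C-8 the acyloxymethyl group, C-7=C-8 is the ring alkene). Late disconnections: the (Z)-cinnamate C=C by Still–Gennari olefination on a C-8 CH2O–phosphonoacetate; the acrylate from a C-2 ethynyl group by Markovnikov hydroalkoxycarbonylation; the C-8 CH2OH from a C-8 ketone by enol triflate formation and Stille hydroxymethylation.
2. Key disconnection: the C-1–C-8a bond of ring B, closed by Michael addition of the C-8/C-8a ketone enolate to the CH2 terminus of an α-substituted acrylate. The enolate is made regiospecifically in the same flask by Cu-catalysed asymmetric conjugate addition of methyl to an achiral 3-alkylcyclohexenone, which sets C-4a.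
3. Enabling feature: in ring A the ring-fusion CH (C-8a) lies between C-8 (the alkene carbon bearing CH2O, a latent ketone carbon) and the quaternary, methyl-bearing C-4a (the β-carbon of that ketone's enone), so C-8a is exactly the enolate carbon left by a methyl 1,4-addition. In ring B the CH2 (C-1) is β to C-2, whose exocyclic acrylate carbon is a latent ester carbonyl, so C-1/C-2 can be the CH2=C unit of an acrylate; C-8a and C-2 stay epimerisable after closure and are relayed thermodynamically from C-4a.
4. Ring order: ring A is bought (3-ethoxycyclohexenone); ring B is the only ring made, in the key step.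

Key step: step 4

Assumption: the enantiomer of the phosphoramidite ligand L* is selected so that methyl adds to the enone face giving the (R)-configured quaternary carbon (the mirror-image ligand is used if the sense on this substrate is opposite), and bis(2,2,2-trifluoroethyl)phosphonoacetic acid (16) is taken as a purchasable reagent.

**Route**

Step 1
Reactants: 1 3-ethoxycyclohex-2-en-1-one; 2 (4-bromobut-1-yn-1-yl)trimethylsilane
Product: 5 3-[4-(trimethylsilyl)but-3-yn-1-yl]cyclohex-2-en-1-one, via Grignard reagent 3 (not isolated), via tertiary carbinol 4 (not isolated)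
Conditions: 2, Mg, THF, 0 °C to rt; then 1, THF, 0 °C; then 1 M aq HCl, rt
Reagents that add atoms: water (O)
Why: Grignard 1,2-addition to the vinylogous ester followed by acid-mediated hydrolysis with allylic transposition (Stork–Danheiser sequence) should give the 3-alkylcyclohexenone; no stereocentre is formed.

Step 2
Reactants: 5 3-[4-(trimethylsilyl)but-3-yn-1-yl]cyclohex-2-en-1-one
Product: 6 3-(but-3-yn-1-yl)cyclohex-2-en-1-one
Conditions: K2CO3 (0.2 equiv), MeOH, rt
Reagents that add atoms: none
Why: Base-catalysed methanolysis of the C(sp)–Si bond (protodesilylation of an alkynylsilane) should free the terminal alkyne without touching the enone.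

Step 3
Reactants: 6 3-(but-3-yn-1-yl)cyclohex-2-en-1-one
Product: 7 methyl 2-methylidene-4-(3-oxocyclohex-1-en-1-yl)butanoate
Conditions: Pd(OAc)2 (1 mol%), 2-(diphenylphosphino)pyridine, MsOH, CO (20 bar), MeOH, 50 °C
Reagents that add atoms: carbon monoxide ([C-]#[O+]); methanol (CO)
Why: Pd–hydride hydroalkoxycarbonylation of a terminal alkyne with a 2-pyridylphosphine ligand is Markovnikov-selective and should place the ester on the internal carbon, giving the 2-substituted acrylate; no stereocentre is formed.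

Step 4
Reactants: 7 methyl 2-methylidene-4-(3-oxocyclohex-1-en-1-yl)butanoate
Product: 10 methyl (2R,4aR,8aR)-4a-methyl-8-oxodecahydronaphthalene-2-carboxylate, via aluminium enolate 8 (not isolated), via cis-fused keto ester 9 (not isolated)
Conditions: CuTC (2 mol%), L* (biphenol-derived phosphoramidite of bis[(S)-1-(naphthalen-2-yl)ethyl]amine, 4 mol%), Me3Al (1.5 equiv), Et2O, −30 °C; then THF (dilute), MeLi (1.5 equiv), −78 to 0 °C; then MeOH, NaOMe, rt; aq Rochelle salt
Reagents that add atoms: trimethylaluminium (C[Al](C)C)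
Why: Proposed new method: Cu(I)/phosphoramidite-catalysed 1,4-addition of Me3Al to the β,β-disubstituted enone sets the quaternary C-4a and leaves, regiospecifically, the dimethylaluminium enolate 8 whose nucleophilic carbon is the future C-8a; conversion into the lithium aluminate with MeLi should trigger intramolecular Michael addition of this carbon to the CH2 terminus of the tethered 2-substituted acrylate (the future C-1), the closest known reaction types being Cu-catalysed conjugate-addition/Michael ring-closure cascades of bis-acceptors through zinc or magnesium enolates and the MeLi activation of aluminium enolates from quaternary-centre-forming additions for C-alkylation. Ring B closes in a 6-(enolexo)-endo-trig mode through a chair-like transition state. C-4a (R) is controlled by the chiral ligand; C-8a is formed kinetically cis (attack perpendicular to the enolate plane on the face of the pseudo-equatorial tether) and C-2 by protonation of the ester enolate, giving 9. Both centres are α to a carbonyl group, so methoxide should equilibrate them to the trans-fused decalone with the equatorial ester (the cis-fused isomer adds gauche interactions and an axial ester has two syn-axial hydrogens), which relays C-8a and C-2 thermodynamically from C-4a. The step needs chemoselectivity for the cyclohexenone over the acrylate, secured by the inertness of α-substituted acrylic esters towards Cu/AlMe3, and site-selectivity for C-8a over the other α-carbon of the ketone, secured because the conjugate addition places the enolate double bond only towards C-8a.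

Step 5
Reactants: 10 methyl (2R,4aR,8aR)-4a-methyl-8-oxodecahydronaphthalene-2-carboxylate
Product: 11 methyl (2R,4aR,8aR)-4a-methyl-8-[(trifluoromethanesulfonyl)oxy]-1,2,3,4,4a,5,6,8a-octahydronaphthalene-2-carboxylate
Conditions: KHMDS (1.1 equiv), THF, −78 °C; then PhNTf2, −78 to 0 °C; aq NH4Cl quench
Reagents that add atoms: N-phenyl-bis(trifluoromethanesulfonimide) (O=S(=O)(N(c1ccccc1)S(=O)(=O)C(F)(F)F)C(F)(F)F)
Why: Kinetic deprotonation by the bulky amide should occur at the C-7 methylene rather than at the hindered ring-fusion methine or α to the less acidic ester, and O-triflation of this enolate fixes the C-7=C-8 double bond of the target without enolising C-8a or C-2.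

Step 6
Reactants: 11 methyl (2R,4aR,8aR)-4a-methyl-8-[(trifluoromethanesulfonyl)oxy]-1,2,3,4,4a,5,6,8a-octahydronaphthalene-2-carboxylate
Product: 12 methyl (2R,4aR,8aR)-8-(hydroxymethyl)-4a-methyl-1,2,3,4,4a,5,6,8a-octahydronaphthalene-2-carboxylate
Conditions: Bu3SnCH2OH, Pd(PPh3)4 (5 mol%), LiCl, 1,4-dioxane, 100 °C
Reagents that add atoms: (tributylstannyl)methanol (OC[Sn](CCCC)(CCCC)CCCC)
Why: Stille cross-coupling of the enol triflate with the α-hydroxymethyl stannane (hydroxymethylation) should install the CH2OH carbon with retention of the alkene position and without touching the stereocentres.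

Step 7
Reactants: 12 methyl (2R,4aR,8aR)-8-(hydroxymethyl)-4a-methyl-1,2,3,4,4a,5,6,8a-octahydronaphthalene-2-carboxylate
Product: 14 [(4aR,7R,8aR)-7-ethynyl-4a-methyl-3,4,4a,5,6,7,8,8a-octahydronaphthalen-1-yl]methanol, via hydroxy aldehyde 13 (not isolated)
Conditions: DIBAL-H (2.2 equiv), CH2Cl2, −78 °C; then MeOH, K2CO3, dimethyl (1-diazo-2-oxopropyl)phosphonate, −78 °C to rt
Reagents that add atoms: dimethyl (1-diazo-2-oxopropyl)phosphonate (CC(=O)C(=[N+]=[N-])P(=O)(OC)OC)
Why: Low-temperature DIBAL-H reduction stops at the aluminium hemiacetal, which is homologated in the same flask with the Ohira–Bestmann reagent (Seyferth–Gilbert homologation) to the terminal alkyne; the C-2 configuration should be kept because the equatorial aldehyde is also the more stable epimer.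

Step 8
Reactants: 14 [(4aR,7R,8aR)-7-ethynyl-4a-methyl-3,4,4a,5,6,7,8,8a-octahydronaphthalen-1-yl]methanol
Product: 15 2-(trimethylsilyl)ethyl 2-[(2R,4aR,8aR)-8-(hydroxymethyl)-4a-methyl-1,2,3,4,4a,5,6,8a-octahydronaphthalen-2-yl]prop-2-enoate
Conditions: Pd(OAc)2 (2 mol%), 2-(diphenylphosphino)pyridine, MsOH, CO (20 bar), 2-(trimethylsilyl)ethanol (10 equiv), toluene, 50 °C
Reagents that add atoms: carbon monoxide ([C-]#[O+]); 2-(trimethylsilyl)ethanol (OCC[Si](C)(C)C)
Why: The same Markovnikov Pd–hydride hydroalkoxycarbonylation, with 2-(trimethylsilyl)ethanol in excess so that it outcompetes the substrate hydroxyl, should build the 2-substituted acrylate as a fluoride-labile ester.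

Step 9
Reactants: 15 2-(trimethylsilyl)ethyl 2-[(2R,4aR,8aR)-8-(hydroxymethyl)-4a-methyl-1,2,3,4,4a,5,6,8a-octahydronaphthalen-2-yl]prop-2-enoate; 16 bis(2,2,2-trifluoroethyl)phosphonoacetic acid
Product: 17 2-(trimethylsilyl)ethyl 2-[(2R,4aR,8aR)-8-[({[bis(2,2,2-trifluoroethoxy)phosphoryl]acetyl}oxy)methyl]-4a-methyl-1,2,3,4,4a,5,6,8a-octahydronaphthalen-2-yl]prop-2-enoate
Conditions: EDC·HCl, DMAP (cat.), CH2Cl2, 0 °C to rt
Reagents that add atoms: none
Why: Carbodiimide (Steglich-type) esterification of the unhindered primary allylic alcohol should proceed without affecting the silylethyl ester or the alkenes.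

Step 10
Reactants: 17 2-(trimethylsilyl)ethyl 2-[(2R,4aR,8aR)-8-[({[bis(2,2,2-trifluoroethoxy)phosphoryl]acetyl}oxy)methyl]-4a-methyl-1,2,3,4,4a,5,6,8a-octahydronaphthalen-2-yl]prop-2-enoate; 18 4-[(tert-butyldimethylsilyl)oxy]benzaldehyde
Product: 19 2-(trimethylsilyl)ethyl 2-[(2R,4aR,8aR)-8-({[(2Z)-3-{4-[(tert-butyldimethylsilyl)oxy]phenyl}prop-2-enoyl]oxy}methyl)-4a-methyl-1,2,3,4,4a,5,6,8a-octahydronaphthalen-2-yl]prop-2-enoate
Conditions: KHMDS, 18-crown-6, THF, −78 °C; aq NH4Cl quench; exclusion of light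
Reagents that add atoms: none
Why: Still–Gennari olefination, in which the electron-poor trifluoroethyl phosphonate with a dissociated potassium counter-ion eliminates rapidly from the kinetically formed adduct, should give the (Z)-cinnamate; the base is consumed by the far more acidic phosphonoacetate, so the rest of the molecule is untouched.

Step 11
Reactants: 19 2-(trimethylsilyl)ethyl 2-[(2R,4aR,8aR)-8-({[(2Z)-3-{4-[(tert-butyldimethylsilyl)oxy]phenyl}prop-2-enoyl]oxy}methyl)-4a-methyl-1,2,3,4,4a,5,6,8a-octahydronaphthalen-2-yl]prop-2-enoate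
Product: 20 2-[(2R,4aR,8aR)-8-({[(2Z)-3-(4-hydroxyphenyl)prop-2-enoyl]oxy}methyl)-4a-methyl-1,2,3,4,4a,5,6,8a-octahydronaphthalen-2-yl]prop-2-enoic acid (CNP0183482.1)
Conditions: TBAF, AcOH, THF, 0 °C to rt, exclusion of light
Reagents that add atoms: none
Why: Fluoride cleaves the aryl silyl ether and the 2-(trimethylsilyl)ethyl ester (β-elimination with loss of ethene) in one operation, while acetic acid buffering and exclusion of light should keep the (Z)-alkene and the allylic ester intact.

**Compound list**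

1 | 3-ethoxycyclohex-2-en-1-one | CCOC1=CC(=O)CCC1 | starting material
2 | (4-bromobut-1-yn-1-yl)trimethylsilane | C[Si](C)(C)C#CCCBr | starting material
3 | [4-(trimethylsilyl)but-3-yn-1-yl]magnesium bromide | C[Si](C)(C)C#CCC[Mg]Br | intermediate
4 | 3-ethoxy-1-[4-(trimethylsilyl)but-3-yn-1-yl]cyclohex-2-en-1-ol (racemic, present as its bromomagnesium alkoxide) | CCOC1=CC(O)(CCC#C[Si](C)(C)C)CCC1 | intermediate
5 | 3-[4-(trimethylsilyl)but-3-yn-1-yl]cyclohex-2-en-1-one | C[Si](C)(C)C#CCCC1=CC(=O)CCC1 | intermediate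
6 | 3-(but-3-yn-1-yl)cyclohex-2-en-1-one | C#CCCC1=CC(=O)CCC1 | intermediate
7 | methyl 2-methylidene-4-(3-oxocyclohex-1-en-1-yl)butanoate | C=C(CCC1=CC(=O)CCC1)C(=O)OC | intermediate
8 | methyl 4-{(1R)-3-[(dimethylalumanyl)oxy]-1-methylcyclohex-2-en-1-yl}-2-methylidenebutanoate | C=C(CC[C@@]1(C)CCCC(O[Al](C)C)=C1)C(=O)OC | intermediate
9 | methyl (4aR,8aS)-4a-methyl-8-oxodecahydronaphthalene-2-carboxylate (cis-fused, C-2 epimers) | COC(=O)C1CC[C@@]2(C)CCCC(=O)[C@H]2C1 | intermediate
10 | methyl (2R,4aR,8aR)-4a-methyl-8-oxodecahydronaphthalene-2-carboxylate | COC(=O)[C@@H]1CC[C@@]2(C)CCCC(=O)[C@@H]2C1 | intermediate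
11 | methyl (2R,4aR,8aR)-4a-methyl-8-[(trifluoromethanesulfonyl)oxy]-1,2,3,4,4a,5,6,8a-octahydronaphthalene-2-carboxylate | COC(=O)[C@@H]1CC[C@@]2(C)CCC=C(OS(=O)(=O)C(F)(F)F)[C@@H]2C1 | intermediate
12 | methyl (2R,4aR,8aR)-8-(hydroxymethyl)-4a-methyl-1,2,3,4,4a,5,6,8a-octahydronaphthalene-2-carboxylate | COC(=O)[C@@H]1CC[C@@]2(C)CCC=C(CO)[C@@H]2C1 | intermediate
13 | (2R,4aR,8aR)-8-(hydroxymethyl)-4a-methyl-1,2,3,4,4a,5,6,8a-octahydronaphthalene-2-carbaldehyde | O=C[C@@H]1CC[C@@]2(C)CCC=C(CO)[C@@H]2C1 | intermediate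
14 | [(4aR,7R,8aR)-7-ethynyl-4a-methyl-3,4,4a,5,6,7,8,8a-octahydronaphthalen-1-yl]methanol | C#C[C@@H]1CC[C@@]2(C)CCC=C(CO)[C@@H]2C1 | intermediate
15 | 2-(trimethylsilyl)ethyl 2-[(2R,4aR,8aR)-8-(hydroxymethyl)-4a-methyl-1,2,3,4,4a,5,6,8a-octahydronaphthalen-2-yl]prop-2-enoate | C=C(C(=O)OCC[Si](C)(C)C)[C@@H]1CC[C@@]2(C)CCC=C(CO)[C@@H]2C1 | intermediate
16 | bis(2,2,2-trifluoroethyl)phosphonoacetic acid | OC(=O)CP(=O)(OCC(F)(F)F)OCC(F)(F)F | starting material
17 | 2-(trimethylsilyl)ethyl 2-[(2R,4aR,8aR)-8-[({[bis(2,2,2-trifluoroethoxy)phosphoryl]acetyl}oxy)methyl]-4a-methyl-1,2,3,4,4a,5,6,8a-octahydronaphthalen-2-yl]prop-2-enoate | C=C(C(=O)OCC[Si](C)(C)C)[C@@H]1CC[C@@]2(C)CCC=C(COC(=O)CP(=O)(OCC(F)(F)F)OCC(F)(F)F)[C@@H]2C1 | intermediate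
18 | 4-[(tert-butyldimethylsilyl)oxy]benzaldehyde | O=Cc1ccc(O[Si](C)(C)C(C)(C)C)cc1 | starting material
19 | 2-(trimethylsilyl)ethyl 2-[(2R,4aR,8aR)-8-({[(2Z)-3-{4-[(tert-butyldimethylsilyl)oxy]phenyl}prop-2-enoyl]oxy}methyl)-4a-methyl-1,2,3,4,4a,5,6,8a-octahydronaphthalen-2-yl]prop-2-enoate | C=C(C(=O)OCC[Si](C)(C)C)[C@@H]1CC[C@@]2(C)CCC=C(COC(=O)/C=C\c3ccc(O[Si](C)(C)C(C)(C)C)cc3)[C@@H]2C1 | intermediate
20 | 2-[(2R,4aR,8aR)-8-({[(2Z)-3-(4-hydroxyphenyl)prop-2-enoyl]oxy}methyl)-4a-methyl-1,2,3,4,4a,5,6,8a-octahydronaphthalen-2-yl]prop-2-enoic acid | C=C(C(=O)O)[C@@H]1CC[C@@]2(C)CCC=C(COC(=O)/C=C\c3ccc(O)cc3)[C@@H]2C1 | target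

**Step count and risks**

Total step count: 11. Longest linear sequence: 11 steps (from 1; compounds 2, 16 and 18 are purchased).

Steps most likely to fail:

1. Step 4 (Proposed new method). What may go wrong: the aluminate enolate may add too slowly to the weakly electrophilic α-substituted acrylate, so that proton transfer or intermolecular Michael oligomerisation takes over. The coordinating ester may also erode the facial selectivity of the methyl addition. Fallback with known chemistry, setting out from 7 and coming back at 10: the conjugate addition is run alone under the same Cu/L*/Me3Al conditions and quenched with aqueous NH4Cl, the established quaternary-centre-forming addition to 3-alkylcyclohexenones, which should give methyl 2-methylidene-4-[(1R)-1-methyl-3-oxocyclohexyl]butanoate F1. F1 is then cyclised under thermodynamic control with NaOMe in MeOH at rt (base-mediated intramolecular Michael addition). Enolisation is reversible, only the α-carbon next to the quaternary centre can reach the acrylate terminus through a six-membered ring, and the same methoxide equilibrates the ring fusion and the ester, so that 10 should result.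

2. Step 7. What may go wrong: over-reduction of the ester to the primary alcohol, and epimerisation α to the transient aldehyde during the basic homologation. Fallback setting out from 12 and coming back at 15 (it replaces steps 7 and 8): the hydroxyl of 12 is silylated (TBSCl, imidazole, DMF) to methyl (2R,4aR,8aR)-8-{[(tert-butyldimethylsilyl)oxy]methyl}-4a-methyl-1,2,3,4,4a,5,6,8a-octahydronaphthalene-2-carboxylate F2. The ester is converted with Me3SiCH2Li (2.5 equiv, THF/pentane, −78 to 0 °C, then MeOH) into the methyl ketone 1-[(2R,4aR,8aR)-8-{[(tert-butyldimethylsilyl)oxy]methyl}-4a-methyl-1,2,3,4,4a,5,6,8a-octahydronaphthalen-2-yl]ethan-1-one F3. Kinetic enolisation at the methyl group (KHMDS, PhNTf2, THF, −78 °C) should give the terminal enol triflate 1-[(2R,4aR,8aR)-8-{[(tert-butyldimethylsilyl)oxy]methyl}-4a-methyl-1,2,3,4,4a,5,6,8a-octahydronaphthalen-2-yl]ethenyl trifluoromethanesulfonate F4. Pd-catalysed alkoxycarbonylation (Pd(OAc)2, PPh3, Et3N, CO 1 atm, 2-(trimethylsilyl)ethanol, DMF, 50 °C) should give 2-(trimethylsilyl)ethyl 2-[(2R,4aR,8aR)-8-{[(tert-butyldimethylsilyl)oxy]methyl}-4a-methyl-1,2,3,4,4a,5,6,8a-octahydronaphthalen-2-yl]prop-2-enoate F5. PPTS in MeOH then removes the silyl ether and returns 15.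

3. Step 11. What may go wrong: base-promoted Z-to-E isomerisation of the p-hydroxycinnamate through its phenoxide, or incomplete cleavage of the silylethyl ester under buffered fluoride. Fallback setting out from 15 and coming back at 20 (it replaces steps 9 to 11 and sets the alkene geometry last): 15 is esterified under Mitsunobu conditions (PPh3, DIAD, THF, 0 °C) with 3-(4-hydroxyphenyl)prop-2-ynoic acid, the far more acidic carboxyl group reacting in preference to the phenol. This should give 2-(trimethylsilyl)ethyl 2-[(2R,4aR,8aR)-8-({[3-(4-hydroxyphenyl)prop-2-ynoyl]oxy}methyl)-4a-methyl-1,2,3,4,4a,5,6,8a-octahydronaphthalen-2-yl]prop-2-enoate F6. TBAF/AcOH in THF then frees 2-[(2R,4aR,8aR)-8-({[3-(4-hydroxyphenyl)prop-2-ynoyl]oxy}methyl)-4a-methyl-1,2,3,4,4a,5,6,8a-octahydronaphthalen-2-yl]prop-2-enoic acid F7, in which no alkene geometry is at stake. Semi-hydrogenation over Lindlar catalyst (H2 1 atm, quinoline, EtOAc, rt) should deliver the (Z)-alkene by syn addition and give 20.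

Further compounds
F1 | step 4 | methyl 2-methylidene-4-[(1R)-1-methyl-3-oxocyclohexyl]butanoate | C=C(CC[C@@]1(C)CCCC(=O)C1)C(=O)OC
F2 | step 7 | methyl (2R,4aR,8aR)-8-{[(tert-butyldimethylsilyl)oxy]methyl}-4a-methyl-1,2,3,4,4a,5,6,8a-octahydronaphthalene-2-carboxylate | COC(=O)[C@@H]1CC[C@@]2(C)CCC=C(CO[Si](C)(C)C(C)(C)C)[C@@H]2C1
F3 | step 7 | 1-[(2R,4aR,8aR)-8-{[(tert-butyldimethylsilyl)oxy]methyl}-4a-methyl-1,2,3,4,4a,5,6,8a-octahydronaphthalen-2-yl]ethan-1-one | CC(=O)[C@@H]1CC[C@@]2(C)CCC=C(CO[Si](C)(C)C(C)(C)C)[C@@H]2C1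
F4 | step 7 | 1-[(2R,4aR,8aR)-8-{[(tert-butyldimethylsilyl)oxy]methyl}-4a-methyl-1,2,3,4,4a,5,6,8a-octahydronaphthalen-2-yl]ethenyl trifluoromethanesulfonate | C=C(OS(=O)(=O)C(F)(F)F)[C@@H]1CC[C@@]2(C)CCC=C(CO[Si](C)(C)C(C)(C)C)[C@@H]2C1
F5 | step 7 | 2-(trimethylsilyl)ethyl 2-[(2R,4aR,8aR)-8-{[(tert-butyldimethylsilyl)oxy]methyl}-4a-methyl-1,2,3,4,4a,5,6,8a-octahydronaphthalen-2-yl]prop-2-enoate | C=C(C(=O)OCC[Si](C)(C)C)[C@@H]1CC[C@@]2(C)CCC=C(CO[Si](C)(C)C(C)(C)C)[C@@H]2C1
F6 | step 11 | 2-(trimethylsilyl)ethyl 2-[(2R,4aR,8aR)-8-({[3-(4-hydroxyphenyl)prop-2-ynoyl]oxy}methyl)-4a-methyl-1,2,3,4,4a,5,6,8a-octahydronaphthalen-2-yl]prop-2-enoate | C=C(C(=O)OCC[Si](C)(C)C)[C@@H]1CC[C@@]2(C)CCC=C(COC(=O)C#Cc3ccc(O)cc3)[C@@H]2C1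
F7 | step 11 | 2-[(2R,4aR,8aR)-8-({[3-(4-hydroxyphenyl)prop-2-ynoyl]oxy}methyl)-4a-methyl-1,2,3,4,4a,5,6,8a-octahydronaphthalen-2-yl]prop-2-enoic acid | C=C(C(=O)O)[C@@H]1CC[C@@]2(C)CCC=C(COC(=O)C#Cc3ccc(O)cc3)[C@@H]2C1
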